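**Retrosynthetic overview**
1. Cut the C2–aryl bond. An enantioselective conjugate arylation of 7-hydroxychromone by a chromen-6-ylboronic acid sets C2.
2. Neither pyran ring is carried in. Ring D comes from an ortho-prenylphenol (DDQ, o-quinone methide, oxa-6π). Ring C comes from an ortho-hydroxyaryl enaminone (acid cyclocondensation). Both are closed in the flask in which the coupling is run.
3. Order of rings: A and B are bought, ring D closes first, ring C second, and then the C–C bond joins the two bicycles.
4. The diprenyl boronic acid comes from 4-iodophenol and two prenyl bromides (aqueous double ortho C-prenylation), followed by I/Li exchange and borylation.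
5. The enaminone comes from 2,4-dihydroxyacetophenone and DMF dimethyl acetal, whose CH becomes C2.

Assumption: the facial selectivity of Pd(OCOCF3)2/t-BuPyOx on chromones is taken to parallel that on cyclic enones, so the (R)-ligand is assigned to the (2S)-product. If the sense is opposite, the (S)-ligand is used with no other change.

Step 1
Reactants: 1 4-iodophenol; 2 prenyl bromide (1-bromo-3-methylbut-2-ene, 2.5 equiv)
Product: 4 4-iodo-2,6-bis(3-methylbut-2-en-1-yl)phenol, via 4-iodo-2-prenylphenol 3 (not isolated)
Conditions: KOH (2.5 equiv), H2O, rt, 24 h, vigorous stirring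
Reagents that add atoms: prenyl bromide 2, CC(C)=CCBr
Why: Aqueous phenoxide ortho C-allylation (two SN2 events at the primary carbon of 2): water hydrogen-bonds the phenoxide oxygen and diverts the soft allylic bromide to carbon, the para position is blocked by iodine, both ortho positions are alkylated in turn (3, then 4), and no stereocenter is formed.

Step 2
Reactants: 4 4-iodo-2,6-bis(3-methylbut-2-en-1-yl)phenol
Product: 6 [4-hydroxy-3,5-bis(3-methylbut-2-en-1-yl)phenyl]boronic acid, via dilithiated phenol 5 (not isolated)
Conditions: B(OiPr)3 (1.5 equiv), n-BuLi (2.2 equiv), THF, −78 °C to rt; then 1 M HCl, 0 °C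
Reagents that add atoms: triisopropyl borate, CC(C)OB(OC(C)C)OC(C)C; water, O
Why: Halogen–lithium exchange followed by electrophilic borylation: the first equivalent of n-BuLi only removes the phenol proton, the second exchanges the aryl iodide at −78 °C far faster than it could deprotonate an allylic position, 5 is trapped at once by the borate already present, and cold dilute acid hydrolyses the borate to 6 without touching the prenyl groups; no stereocenter is formed.

Step 3
Reactants: 7 2,4-dihydroxyacetophenone; 8 N,N-dimethylformamide dimethyl acetal (1.2 equiv)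
Product: 9 (E)-3-(dimethylamino)-1-(2,4-dihydroxyphenyl)prop-2-en-1-one
Conditions: toluene, 85 °C, 3 h, MeOH distilled off
Reagents that add atoms: N,N-dimethylformamide dimethyl acetal 8, COC(OC)N(C)C
Why: Amide-acetal condensation (enaminone synthesis): the methyl ketone of 7 condenses with the formamide acetal with loss of two MeOH to give the hydrogen-bonded push–pull (E)-enaminone, only a small excess of 8 and moderate heat being used so that the 4-OH is not O-methylated; the new CH is the future C2 and no stereocenter is formed yet.

Step 4
Reactants: 6 [4-hydroxy-3,5-bis(3-methylbut-2-en-1-yl)phenyl]boronic acid (1.5 equiv); 9 (E)-3-(dimethylamino)-1-(2,4-dihydroxyphenyl)prop-2-en-1-one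
Product: 13 (2S)-7-hydroxy-2-[2,2-dimethyl-8-(3-methylbut-2-en-1-yl)-2H-chromen-6-yl]chroman-4-one, via o-quinone methide 10 (not isolated), via chromenylboronic acid 11 (not isolated), via 7-hydroxychromone 12 (not isolated)
Conditions: DDQ (1.0 equiv per 6), ClCH2CH2Cl, 60 °C, 1 h; add 9, CF3CO2H (1.1 equiv), H2O (5 equiv), 60 °C, 30 min; add Pd(OCOCF3)2 (10 mol %), (R)-t-BuPyOx (12 mol %), NH4PF6 (30 mol %), 60 °C, 24 h; one flask, one work-up
Reagents that add atoms: none
Why: Proposed new method: three individually known events are run in one flask, namely DDQ abstracts hydride from a benzylic–allylic CH2 of 6 to give o-quinone methide 10, which closes ring D by oxa-6π electrocyclisation to 11 (dehydrogenative chromene synthesis), acid then closes ring C by 6-endo addition–elimination of the ortho-phenol on protonated 9 with loss of Me2NH to give 12 (enaminone-to-chromone cyclocondensation), and the cationic aryl–palladium species made from 11 (divalent palladium throughout) inserts the C2=C3 bond of 12 on the face left open by the tert-butyl group of the (R)-ligand and is released by protonolysis of the palladium enolate, which sets (2S); the closest known reaction type is the palladium/pyridine-oxazoline-catalysed asymmetric conjugate addition of arylboronic acids to chromones, which runs in wet solvent with ammonium salts and trifluoroacetate present, so the insoluble reduced DDQ and the protonated amine should be spectators.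

**Compound list**
1 | 4-iodophenol | Oc1ccc(I)cc1 | starting material
2 | prenyl bromide (1-bromo-3-methylbut-2-ene) | CC(C)=CCBr | starting material
3 | 4-iodo-2-(3-methylbut-2-en-1-yl)phenol | CC(C)=CCc1cc(I)ccc1O | intermediate
4 | 4-iodo-2,6-bis(3-methylbut-2-en-1-yl)phenol | CC(C)=CCc1cc(I)cc(CC=C(C)C)c1O | intermediate
5 | lithium 4-lithio-2,6-bis(3-methylbut-2-en-1-yl)phenoxide | [Li]c1cc(CC=C(C)C)c(O[Li])c(CC=C(C)C)c1 | intermediate
6 | [4-hydroxy-3,5-bis(3-methylbut-2-en-1-yl)phenyl]boronic acid | CC(C)=CCc1cc(B(O)O)cc(CC=C(C)C)c1O | intermediate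
7 | 2,4-dihydroxyacetophenone | CC(=O)c1ccc(O)cc1O | starting material
8 | N,N-dimethylformamide dimethyl acetal | COC(OC)N(C)C | starting material
9 | (E)-3-(dimethylamino)-1-(2,4-dihydroxyphenyl)prop-2-en-1-one | CN(C)/C=C/C(=O)c1ccc(O)cc1O | intermediate
10 | [5-(3-methylbut-2-en-1-yl)-3-(3-methylbut-2-en-1-ylidene)-4-oxocyclohexa-1,5-dien-1-yl]boronic acid (o-quinone methide) | O=C1C(=CC=C(C)C)C=C(B(O)O)C=C1CC=C(C)C | intermediate
11 | [2,2-dimethyl-8-(3-methylbut-2-en-1-yl)-2H-chromen-6-yl]boronic acid | CC(C)=CCc1cc(B(O)O)cc2c1OC(C)(C)C=C2 | intermediate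
12 | 7-hydroxy-4H-chromen-4-one | O=c1ccoc2cc(O)ccc12 | intermediate
13 | (2S)-7-hydroxy-2-[2,2-dimethyl-8-(3-methylbut-2-en-1-yl)-2H-chromen-6-yl]chroman-4-one | CC(C)=CCc1cc([C@@H]2CC(=O)c3ccc(O)cc3O2)cc2c1OC(C)(C)C=C2 | target

**Step count:** 4 steps in total. **Longest linear sequence:** 3 steps (1 → 4 → 6 → 13).

**Steps most likely to fail**

**Step 4.**
- Para-alkoxy arylboronic acids protodeboronate easily and tend to give lower ee in this catalysis. One recrystallisation of 13 is foreseen.
- Reduced DDQ or the ammonium salt may slow the catalyst.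
- The chromene is acid-sensitive.

The fallback gives up the C2–aryl coupling, builds ring C around an aldehyde carbon and then resolves. It sets out from 4 and 7 and comes back at 13. Compound 4 is dilithiated to 5 as in step 2 and quenched with DMF to give 4-hydroxy-3,5-diprenylbenzaldehyde F1. DDQ in toluene closes ring D to 2,2-dimethyl-8-prenyl-2H-chromene-6-carbaldehyde F2. In the same flask, 7 and pyrrolidine in MeOH at 60 °C join the halves by enamine aldol condensation to the 2'-hydroxychalcone F3. This closes ring C by oxa-Michael addition to the racemic flavanone F4. Kinetic resolution follows by asymmetric transfer hydrogenation with RuCl[(R,R)-TsDPEN](p-cymene) and HCO2H/Et3N, stopped a little past half conversion. It reduces the (2R)-ketone to the cis-(2R,4R)-flavan-4-ol F5 and leaves 13, which is separated by chromatography.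

**Step 1.** O-alkylation, mono-alkylation and chroman formation compete, so the yield is moderate at best. The fallback drops the halide and puts boron in by C–H activation. It sets out from 2 (plus commercial phenol) and comes back at 6, so it also bypasses step 2. Sodium phenoxide (phenol, NaH) in toluene is C-alkylated with 2 to 2,6-diprenylphenol F6. Borylation with [Ir(OMe)(cod)]2, dtbpy and B2pin2 at 60 °C goes to the only unhindered C–H, para to the oxygen, and gives the pinacol boronate F7. Transesterification with methylboronic acid in aqueous acetone (catalytic CF3CO2H) releases 6.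

**Step 2.** The dianion 5 may be poorly soluble or be butylated, and 6 may protodeboronate during the acidic work-up. The fallback replaces organolithium chemistry by cross-coupling. It sets out from 4 and comes back at 6. Treatment with Pd(OAc)2, XPhos, KOAc and B2(OH)4 in EtOH at 80 °C borylates the free iodophenol directly to the boronic acid under near-neutral conditions.

**Further compounds**
F1 | step 4 | 4-hydroxy-3,5-bis(3-methylbut-2-en-1-yl)benzaldehyde | CC(C)=CCc1cc(C=O)cc(CC=C(C)C)c1O
F2 | step 4 | 2,2-dimethyl-8-(3-methylbut-2-en-1-yl)-2H-chromene-6-carbaldehyde | CC(C)=CCc1cc(C=O)cc2c1OC(C)(C)C=C2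
F3 | step 4 | (E)-1-(2,4-dihydroxyphenyl)-3-[2,2-dimethyl-8-(3-methylbut-2-en-1-yl)-2H-chromen-6-yl]prop-2-en-1-one | CC(C)=CCc1cc(/C=C/C(=O)c2ccc(O)cc2O)cc2c1OC(C)(C)C=C2
F4 | step 4 | racemic 7-hydroxy-2-[2,2-dimethyl-8-(3-methylbut-2-en-1-yl)-2H-chromen-6-yl]chroman-4-one | CC(C)=CCc1cc(C2CC(=O)c3ccc(O)cc3O2)cc2c1OC(C)(C)C=C2
F5 | step 4 | (2R,4R)-2-[2,2-dimethyl-8-(3-methylbut-2-en-1-yl)-2H-chromen-6-yl]chromane-4,7-diol | CC(C)=CCc1cc([C@H]2C[C@@H](O)c3ccc(O)cc3O2)cc2c1OC(C)(C)C=C2
F6 | step 1 | 2,6-bis(3-methylbut-2-en-1-yl)phenol | CC(C)=CCc1cccc(CC=C(C)C)c1O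
F7 | step 1 | 2,6-bis(3-methylbut-2-en-1-yl)-4-(4,4,5,5-tetramethyl-1,3,2-dioxaborolan-2-yl)phenol | CC(C)=CCc1cc(B2OC(C)(C)C(C)(C)O2)cc(CC=C(C)C)c1O
F0 | step 2 | none | none
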